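**Strategy.** The butenolide is cut at O–C6 and C11–C12, which excises CO2 and leaves a ten-membered dienone whose C6 carbonyl and exocyclic C11 stand 1,4 across the C7=C11 bond of the five-membered lactone ring fused at C6–C7. The precursor 13 masks C6=O as a silyl enol ether and makes C11 nucleophilic through a phenylsulfonyl group (polarity reversal of an enone β-carbon). In one flask the C11 carbanion takes up CO2, fluoride unmasks the ketone, sulfinate leaves to restore C7=C11, and the carboxylate oxygen closes onto C6. The ring itself comes from an anionic oxy-Cope ring expansion of a carvone-derived divinylcyclohexenol.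

Key step: step 8

Remark (numbering and configuration): germacrane numbering is used for the ten-membered-ring compounds: ring C1–C10, lactone O on C6, C11 = lactone α-carbon, C12 = lactone C=O, C13 = CH2O, C14 on C10, C15 on C4. "Nor" names mark carbons not yet present. The target is read as 1R,3S,6R with a 4Z olefin. TBS = tert-butyldimethylsilyl, TES = triethylsilyl.

**Step 1**
Reactants: 1 (S)-(+)-carvone
Product: 2 (1S,5S)-cis-carveol
Conditions: NaBH4, CeCl3·7H2O, MeOH, −20 °C
Reagents that add atoms: none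
Why: Luche 1,2-reduction with hydride delivered anti to the isopropenyl group should give the cis-alcohol, which sets the carbinol centre (the later C3) as S.

**Step 2**
Reactants: 2 (1S,5S)-cis-carveol
Product: 3 (1S,5S)-cis-carveol TBS ether
Conditions: TBSCl, imidazole, DMF, rt
Reagents that add atoms: tert-butyldimethylsilyl chloride, CC(C)(C)[Si](C)(C)Cl
Why: standard silylation of a secondary allylic alcohol gives an ether that survives the organometallic and strongly basic steps that follow.

**Step 3**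
Reactants: 3 (1S,5S)-cis-carveol TBS ether
Product: 4 (4S,6S)-4-(tert-butyldimethylsilyloxy)-3-methyl-6-(prop-1-en-2-yl)cyclohex-2-en-1-one
Conditions: Rh2(caprolactamate)4 (cat.), t-BuOOH (70 % aq.), CH2Cl2, rt
Reagents that add atoms: tert-butyl hydroperoxide, CC(C)(C)OO
Why: dirhodium-catalysed allylic oxidation by tert-butylperoxyl radicals should convert the only ring allylic methylene (next to the unsubstituted olefin carbon, as in 1-methylcyclohexene to 3-methylcyclohexenone) into the ketone without base, so the isopropenyl group is not drawn into conjugation; no stereocentre is created.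

**Step 4**
Reactants: 4 (4S,6S)-4-(tert-butyldimethylsilyloxy)-3-methyl-6-(prop-1-en-2-yl)cyclohex-2-en-1-one; 5 vinylmagnesium bromide
Product: 6 (1S,4S,6S)-4-(tert-butyldimethylsilyloxy)-1-ethenyl-3-methyl-6-(prop-1-en-2-yl)cyclohex-2-en-1-ol
Conditions: CeCl3 (anhydrous), THF, −78 °C; aq. NH4Cl
Reagents that add atoms: none
Why: organocerium 1,2-addition suppresses enolisation of the doubly activated C6–H and conjugate addition, and attack anti to the adjacent isopropenyl group (and the cis silyloxy group) should place vinyl trans to isopropenyl (new centre 1S).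

**Step 5**
Reactants: 6 (1S,4S,6S)-4-(tert-butyldimethylsilyloxy)-1-ethenyl-3-methyl-6-(prop-1-en-2-yl)cyclohex-2-en-1-ol; 7 (tert-butyldimethylsilyloxy)acetaldehyde
Product: 9 (3S)-11-hydroxy-3,13-bis(tert-butyldimethylsilyloxy)-12-norgermacra-1(10)E,4Z-dien-6-one, via potassium enolate 8 (not isolated)
Conditions: KHMDS, 18-crown-6, THF, 0 °C → rt; then 7, −78 °C; aq. NH4Cl
Reagents that add atoms: none
Why: anionic oxy-Cope rearrangement through a chair transition state with both alkenyl groups equatorial should give the E C1=C10 olefin while the ring Z olefin is carried over, and the regiodefined C6/C7 enolate is intercepted in an aldol addition whose new C7 and C11 centres (mixture) are erased in step 6.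

**Step 6**
Reactants: 9 (3S)-11-hydroxy-3,13-bis(tert-butyldimethylsilyloxy)-12-norgermacra-1(10)E,4Z-dien-6-one
Product: 11 (3S)-3,13-bis(tert-butyldimethylsilyloxy)-12-norgermacra-1(10)E,4Z,7(11)E-trien-6-one, via mesylate 10 (not isolated)
Conditions: MsCl, Et3N, CH2Cl2, 0 °C; then DBU, rt
Reagents that add atoms: none
Why: mesylation and E1cB elimination through the C7 enolate should give the thermodynamically preferred E-alkylidene ketone (CH2OTBS anti to the carbonyl).

**Step 7**
Reactants: 11 (3S)-3,13-bis(tert-butyldimethylsilyloxy)-12-norgermacra-1(10)E,4Z,7(11)E-trien-6-one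
Product: 13 (3S)-11-(phenylsulfonyl)-3,13-bis(tert-butyldimethylsilyloxy)-6-(triethylsilyloxy)-12-norgermacra-1(10)E,4Z,6-triene, via sulfonyl ketone 12 (not isolated)
Conditions: PhSO2H, CH2Cl2, rt; then Et3N, TESOTf, −78 → 0 °C
Reagents that add atoms: benzenesulfinic acid, O=S(O)c1ccccc1; triethylsilyl trifluoromethanesulfonate, CC[Si](CC)(CC)OS(=O)(=O)C(F)(F)F
Why: sulfa-Michael addition should occur at the exocyclic β-carbon C11 (C4 is β,β-disubstituted), and soft enolisation/silylation toward C7, the only enolisable α-position, avoids a free enolate that would expel sulfinate; the C11 configuration is inconsequential.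

**Step 8**
Reactants: 13 (3S)-11-(phenylsulfonyl)-3,13-bis(tert-butyldimethylsilyloxy)-6-(triethylsilyloxy)-12-norgermacra-1(10)E,4Z,6-triene
Product: 16 (3S)-6-hydroxy-3,13-bis(tert-butyldimethylsilyloxy)germacra-1(10)E,4Z,7(11)-trien-12,6-olide, via lithium sulfonyl carboxylate 14 (not isolated), via keto acid 15 (not isolated)
Conditions: LDA, THF, −78 °C; CO2 (1 atm), −78 → −40 °C; then TBAF (1.1 equiv), −78 → 0 °C; aq. HCl work-up
Reagents that add atoms: carbon dioxide, O=C=O
Why: LDA removes the C11–H that is both α to the sulfone and allylic to the C6=C7 enol ether, and the sulfone-stabilised carbanion adds to CO2 at C11 (C11–C12 bond). Fluoride then cleaves the enol silyl ether, the liberated C6/C7 enolate expels benzenesulfinate (E1cB) to restore C7=C11, and on acidification the carboxylic acid oxygen adds to the C6 ketone (O–C6 bond). The closest known reaction type is the use of β-sulfonyl carbonyl derivatives as β-acylvinyl anion equivalents (sulfone carbanion plus electrophile, then sulfinate loss), here with CO2 as the electrophile. The five-membered lactone ring closes by 5-exo-trig addition of the carboxyl oxygen to the C6 carbonyl, the ring–chain tautomerism of a (Z)-4-oxo-2-enoic acid. The new C6 hemiketal centre forms without control and is replaced in step 9. The step needs α- and not γ-attack of the allylic anion, which the sulfone secures, and the Z geometry at C7=C11, which is secured because sulfinate adds back reversibly to the E acid while ring closure removes the Z acid.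

**Step 9**
Reactants: 16 (3S)-6-hydroxy-3,13-bis(tert-butyldimethylsilyloxy)germacra-1(10)E,4Z,7(11)-trien-12,6-olide
Product: 17 (3S,6R)-3,13-bis(tert-butyldimethylsilyloxy)germacra-1(10)E,4Z,7(11)-trien-12,6-olide
Conditions: Et3SiH (excess), BF3·OEt2, CH2Cl2, −78 °C
Reagents that add atoms: none
Why: ionic hydrogenation of the pseudo-acid through the ring acyloxocarbenium ion (as for hydroxy-lactams and hydroxyphthalides) should deliver hydride to C6 (1,2-mode) from the face of the planar C3–C8 segment that is not spanned by the C2–C1=C10–C9 bridge; the C3–O bond lies on that face, so H-6 ends cis to O-3 (6R).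

**Step 10**
Reactants: 17 (3S,6R)-3,13-bis(tert-butyldimethylsilyloxy)germacra-1(10)E,4Z,7(11)-trien-12,6-olide
Product: 18 (3S,6R)-3,13-dihydroxygermacra-1(10)E,4Z,7(11)-trien-12,6-olide
Conditions: HF·pyridine, pyridine, THF, 0 °C → rt
Reagents that add atoms: none
Why: buffered fluoride cleaves both silyl ethers without the basic conditions that would deprotonate the γ-position (C6) of the butenolide.

**Step 11**
Reactants: 18 (3S,6R)-3,13-dihydroxygermacra-1(10)E,4Z,7(11)-trien-12,6-olide
Product: 19 (3S,6R)-3,13-diacetoxygermacra-1(10)E,4Z,7(11)-trien-12,6-olide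
Conditions: Ac2O, pyridine, DMAP (cat.), CH2Cl2, 0 °C
Reagents that add atoms: acetic anhydride, CC(=O)OC(C)=O
Why: standard acylation of the primary and the secondary allylic alcohol under mildly basic conditions leaves both stereocentres untouched.

**Step 12**
Reactants: 19 (3S,6R)-3,13-diacetoxygermacra-1(10)E,4Z,7(11)-trien-12,6-olide
Product: 20 (1R,3S,6R)-3,13-diacetoxy-1-hydroperoxygermacra-4Z,7(11),10(14)-trien-12,6-olide
Conditions: O2, tetraphenylporphyrin (cat.), visible light, CH2Cl2, −20 °C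
Reagents that add atoms: dioxygen, O=O
Why: Schenck ene reaction of singlet oxygen with the electron-rich E C1=C10 olefin (C4=C5 is deactivated by two allylic acyloxy groups, C7=C11 is electron-poor) should put oxygen on C1 from the exposed outer face with hydrogen abstraction from the C14 methyl on the more crowded side of the olefin, which is expected to give the 1R (1,3-cis) hydroperoxide and the C10=C14 methylene.

**Compound list**

1 | (S)-(+)-carvone | CC1=CC[C@H](C(C)=C)CC1=O | starting material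
2 | (1S,5S)-cis-carveol | CC1=CC[C@H](C(C)=C)C[C@@H]1O | intermediate
3 | (1S,5S)-cis-carveol TBS ether | CC1=CC[C@H](C(C)=C)C[C@@H]1O[Si](C)(C)C(C)(C)C | intermediate
4 | (4S,6S)-4-(tert-butyldimethylsilyloxy)-3-methyl-6-(prop-1-en-2-yl)cyclohex-2-en-1-one (silyloxy and isopropenyl cis) | CC1=CC(=O)[C@H](C(C)=C)C[C@@H]1O[Si](C)(C)C(C)(C)C | intermediate
5 | vinylmagnesium bromide | C=C[Mg]Br | starting material
6 | (1S,4S,6S)-4-(tert-butyldimethylsilyloxy)-1-ethenyl-3-methyl-6-(prop-1-en-2-yl)cyclohex-2-en-1-ol (vinyl trans to isopropenyl) | CC1=C[C@@](O)(C=C)[C@H](C(C)=C)C[C@@H]1O[Si](C)(C)C(C)(C)C | intermediate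
7 | (tert-butyldimethylsilyloxy)acetaldehyde | O=CCO[Si](C)(C)C(C)(C)C | starting material
8 | potassium enolate of (3S)-3-(tert-butyldimethylsilyloxy)-11,12,13-trinorgermacra-1(10)E,4Z-dien-6-one (not isolated) | C/C1=C\C[C@H](O[Si](C)(C)C(C)(C)C)/C(C)=C\C([O-])=CCC1.[K+] | intermediate
9 | (3S)-11-hydroxy-3,13-bis(tert-butyldimethylsilyloxy)-12-norgermacra-1(10)E,4Z-dien-6-one (C7/C11 epimers) | C/C1=C\C[C@H](O[Si](C)(C)C(C)(C)C)/C(C)=C\C(=O)C(C(O)CO[Si](C)(C)C(C)(C)C)CC1 | intermediate
10 | 11-O-methanesulfonate of 9 (not isolated) | C/C1=C\C[C@H](O[Si](C)(C)C(C)(C)C)/C(C)=C\C(=O)C(C(OS(C)(=O)=O)CO[Si](C)(C)C(C)(C)C)CC1 | intermediate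
11 | (3S)-3,13-bis(tert-butyldimethylsilyloxy)-12-norgermacra-1(10)E,4Z,7(11)E-trien-6-one | C/C1=C\C[C@H](O[Si](C)(C)C(C)(C)C)/C(C)=C\C(=O)/C(=C/CO[Si](C)(C)C(C)(C)C)CC1 | intermediate
12 | (3S)-11-(phenylsulfonyl)-3,13-bis(tert-butyldimethylsilyloxy)-12-norgermacra-1(10)E,4Z-dien-6-one (C7/C11 epimers, not isolated) | C/C1=C\C[C@H](O[Si](C)(C)C(C)(C)C)/C(C)=C\C(=O)C(C(CO[Si](C)(C)C(C)(C)C)S(=O)(=O)c2ccccc2)CC1 | intermediate
13 | (3S)-11-(phenylsulfonyl)-3,13-bis(tert-butyldimethylsilyloxy)-6-(triethylsilyloxy)-12-norgermacra-1(10)E,4Z,6-triene (C11 epimers; C6=C7 geometry not defined) | C/C1=C\C[C@H](O[Si](C)(C)C(C)(C)C)/C(C)=C\C(O[Si](CC)(CC)CC)=C(C(CO[Si](C)(C)C(C)(C)C)S(=O)(=O)c2ccccc2)CC1 | intermediate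
14 | lithium (3S)-11-(phenylsulfonyl)-3,13-bis(tert-butyldimethylsilyloxy)-6-(triethylsilyloxy)germacra-1(10)E,4Z,6-trien-12-oate (not isolated) | C/C1=C\C[C@H](O[Si](C)(C)C(C)(C)C)/C(C)=C\C(O[Si](CC)(CC)CC)=C(C(CO[Si](C)(C)C(C)(C)C)(C(=O)[O-])S(=O)(=O)c2ccccc2)CC1.[Li+] | intermediate
15 | (3S)-6-oxo-3,13-bis(tert-butyldimethylsilyloxy)germacra-1(10)E,4Z,7(11)Z-trien-12-oic acid (not isolated) | C/C1=C\C[C@H](O[Si](C)(C)C(C)(C)C)/C(C)=C\C(=O)/C(=C(/CO[Si](C)(C)C(C)(C)C)C(=O)O)CC1 | intermediate
16 | (3S)-6-hydroxy-3,13-bis(tert-butyldimethylsilyloxy)germacra-1(10)E,4Z,7(11)-trien-12,6-olide (C6 epimers) | C/C1=C\C[C@H](O[Si](C)(C)C(C)(C)C)/C(C)=C\C2(O)OC(=O)C(CO[Si](C)(C)C(C)(C)C)=C2CC1 | intermediate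
17 | (3S,6R)-3,13-bis(tert-butyldimethylsilyloxy)germacra-1(10)E,4Z,7(11)-trien-12,6-olide | C/C1=C\C[C@H](O[Si](C)(C)C(C)(C)C)/C(C)=C\[C@H]2OC(=O)C(CO[Si](C)(C)C(C)(C)C)=C2CC1 | intermediate
18 | (3S,6R)-3,13-dihydroxygermacra-1(10)E,4Z,7(11)-trien-12,6-olide | C/C1=C\C[C@H](O)/C(C)=C\[C@H]2OC(=O)C(CO)=C2CC1 | intermediate
19 | (3S,6R)-3,13-diacetoxygermacra-1(10)E,4Z,7(11)-trien-12,6-olide | C/C1=C\C[C@H](OC(C)=O)/C(C)=C\[C@H]2OC(=O)C(COC(C)=O)=C2CC1 | intermediate
20 | (1R,3S,6R)-3,13-diacetoxy-1-hydroperoxygermacra-4Z,7(11),10(14)-trien-12,6-olide | C=C1CCC2=C(COC(C)=O)C(=O)O[C@@H]2/C=C(/C)[C@@H](OC(C)=O)C[C@H]1OO | target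

**Total step count:** 12. **Longest linear sequence:** 12 steps (from 1; 5 and 7 are purchased).

**Steps most likely to fail**

Step 8. The allylic sulfonyl anion may be carboxylated at its γ-terminus (C6), may lose the β-silyloxide at C13 before it captures CO2, or the sulfinate loss and E-to-Z funnelling may stall. The fallback makes the C11–C12 bond by nickel-catalysed reductive coupling of a vinyl iodide with CO2 and keeps the same ring closure. It sets out from 13: LDA then Bu3SnCl gives the α-stannyl sulfone F1; TBAF unmasks C6 and sulfinate loss gives the β-stannyl dienone F2 (tin cis to the carbonyl through O→Sn coordination); I2 gives the (Z)-β-iodo dienone F3; NiCl2(PPh3)2 (cat.), Mn, Et4NI, CO2 (1 atm), DMI, rt then gives acid 15, which closes on acidic work-up, and the route is rejoined at 16.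

Step 9. Hydride may be delivered to the vinylogous terminus C4 (giving the γ-ylidene lactone) or to the bridged face, and the Lewis acid may trigger transannular cyclisation of the 1(10),4-diene. The fallback replaces the free cation by a π-allylpalladium complex under neutral conditions. It sets out from 16: Ac2O, pyridine, DMAP gives the C6 pseudo-ester acetate F4 (a cyclic acylal); Pd(PPh3)4 (cat.), Bu3SnH, THF, rt ionises the acetate, and hydride transfer from palladium to the oxygen-bearing terminus C6 (as in palladium chemistry of allylic gem-diesters) on the unbridged face returns to the route at 17.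

Step 12. Singlet oxygen may attack C1 with poor facial selectivity, or abstract hydrogen from C2 and give the tertiary C10 hydroperoxide. The fallback sets C1 by reagent control and introduces the peroxide by SN2 displacement. It sets out from 19: photo-oxygenation gives the crude C1-epimeric hydroperoxides F5, reduced in situ with PPh3 to the allylic alcohols F6; Dess–Martin periodinane gives the 10(14)-en-1-one F7; (R)-Me-CBS (cat.) with catecholborane at −78 °C gives the (1S)-alcohol F8; MsCl, Et3N at −30 °C gives the mesylate F9; potassium 2-methoxyprop-2-yl peroxide (from the hydroperoxide and KOtBu, 18-crown-6, THF, 0 °C) displaces it with inversion to the perketal F10; AcOH–THF–H2O then releases the hydroperoxide and the route is rejoined at 20.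

**Further compounds**

F1 | step 8 | (3S)-11-(phenylsulfonyl)-11-(tributylstannyl)-3,13-bis(tert-butyldimethylsilyloxy)-6-(triethylsilyloxy)-12-norgermacra-1(10)E,4Z,6-triene | C/C1=C\C[C@H](O[Si](C)(C)C(C)(C)C)/C(C)=C\C(O[Si](CC)(CC)CC)=C(C(CO[Si](C)(C)C(C)(C)C)([Sn](CCCC)(CCCC)CCCC)S(=O)(=O)c2ccccc2)CC1
F2 | step 8 | (3S)-11-(tributylstannyl)-3,13-bis(tert-butyldimethylsilyloxy)-12-norgermacra-1(10)E,4Z,7(11)Z-trien-6-one | C/C1=C\C[C@H](O[Si](C)(C)C(C)(C)C)/C(C)=C\C(=O)/C(=C(\[Sn](CCCC)(CCCC)CCCC)CO[Si](C)(C)C(C)(C)C)CC1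
F3 | step 8 | (3S)-11-iodo-3,13-bis(tert-butyldimethylsilyloxy)-12-norgermacra-1(10)E,4Z,7(11)Z-trien-6-one | C/C1=C\C[C@H](O[Si](C)(C)C(C)(C)C)/C(C)=C\C(=O)/C(=C(\I)CO[Si](C)(C)C(C)(C)C)CC1
F4 | step 9 | (3S)-6-acetoxy-3,13-bis(tert-butyldimethylsilyloxy)germacra-1(10)E,4Z,7(11)-trien-12,6-olide (C6 epimers) | C/C1=C\C[C@H](O[Si](C)(C)C(C)(C)C)/C(C)=C\C2(OC(C)=O)OC(=O)C(CO[Si](C)(C)C(C)(C)C)=C2CC1
F5 | step 12 | (3S,6R)-3,13-diacetoxy-1-hydroperoxygermacra-4Z,7(11),10(14)-trien-12,6-olide, C1 epimers (crude) | C=C1CCC2=C(COC(C)=O)C(=O)O[C@@H]2/C=C(/C)[C@@H](OC(C)=O)CC1OO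
F6 | step 12 | (3S,6R)-3,13-diacetoxy-1-hydroxygermacra-4Z,7(11),10(14)-trien-12,6-olide, C1 epimers | C=C1CCC2=C(COC(C)=O)C(=O)O[C@@H]2/C=C(/C)[C@@H](OC(C)=O)CC1O
F7 | step 12 | (3S,6R)-3,13-diacetoxy-1-oxogermacra-4Z,7(11),10(14)-trien-12,6-olide | C=C1CCC2=C(COC(C)=O)C(=O)O[C@@H]2/C=C(/C)[C@@H](OC(C)=O)CC1=O
F8 | step 12 | (1S,3S,6R)-3,13-diacetoxy-1-hydroxygermacra-4Z,7(11),10(14)-trien-12,6-olide | C=C1CCC2=C(COC(C)=O)C(=O)O[C@@H]2/C=C(/C)[C@@H](OC(C)=O)C[C@@H]1O
F9 | step 12 | (1S,3S,6R)-3,13-diacetoxy-1-(methanesulfonyloxy)germacra-4Z,7(11),10(14)-trien-12,6-olide | C=C1CCC2=C(COC(C)=O)C(=O)O[C@@H]2/C=C(/C)[C@@H](OC(C)=O)C[C@@H]1OS(C)(=O)=O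
F10 | step 12 | (1R,3S,6R)-3,13-diacetoxy-1-[(2-methoxypropan-2-yl)peroxy]germacra-4Z,7(11),10(14)-trien-12,6-olide | C=C1CCC2=C(COC(C)=O)C(=O)O[C@@H]2/C=C(/C)[C@@H](OC(C)=O)C[C@H]1OOC(C)(C)OC
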